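## Retrosynthetic overview

1. C11–Br goes on last: trans-selective bromination of the kinetic silyl dienol ether of (S)-hydroxy enone 14, directed by the C10 oxygen.
2. The cyclopentenone (the only carbocycle; C10–C11 bond) is closed by a conrotatory 4π closure of the oxidopentadienyl (1,4-dihydroxypentadienyl) cation of Z-keto-enal 12 under chiral phosphoric acid control. This is the pericyclic event by which allene oxide cyclase closes the cyclopentenone oxylipins.
3. Keto-enal 12 comes from furan 10 by singlet-oxygen dioxygenation and reduction (a lipoxygenase-like installation of O2).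
4. Furan 10 (a temporary ring, formed first) comes from a propargyl Claisen rearrangement that forges C9–C13, followed by heterocyclisation, from alkynol 3 and acetal 6.
5. 3 comes from propargyl alcohol and (Z)-1-bromopent-2-ene; 6 from methyl undec-10-enoate.

Atom labels: ring carbons carry oxylipin numbers, C9 (ester chain), C10 (CHOH), C11 (CHBr), C12 (C=O), C13 (pentenyl chain).

Assumption 1: the presumed biosynthesis is the oxylipin allene oxide synthase/cyclase pathway (dioxygenation, then conrotatory 4π closure of an oxidopentadienyl cation), followed by haloperoxidase bromination.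

Assumption 2: the sense of induction of the chiral acid in step 5 is not known in advance; the catalyst enantiomer that gives the 5S alcohol is chosen by trial.

## Route

Step 1
Reactants: 1 prop-2-yn-1-ol; 2 (2Z)-1-bromopent-2-ene
Product: 3 (5Z)-oct-5-en-2-yn-1-ol
Conditions: CuI (10 mol%), NaI (10 mol%), K2CO3 (1.5 equiv), DMF, 20 °C
Reagents that add atoms: none
Why: copper acetylide allylic substitution (Jeffery-type alkyne–allyl halide coupling) at the primary sp3 carbon gives the skipped enyne with the Z alkene untouched, and no stereocentre is formed.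

Step 2
Reactants: 4 methyl undec-10-enoate
Product: 6 methyl 10,10-dimethoxydecanoate, via methyl 10-oxodecanoate 5 (not isolated)
Conditions: O3, CH2Cl2/MeOH, −78 °C; Me2S, −78 → 20 °C; then TsOH·H2O (2 mol%), MeOH, 20 °C
Reagents that add atoms: ozone, [O-][O+]=O; methanol, CO
Why: ozonolysis with reductive work-up cleaves the terminal alkene to the C10 aldehyde, which is converted in the same methanolic solution into its dimethyl acetal (acid-catalysed acetalisation), the ester being inert and no stereocentre being formed.

Step 3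
Reactants: 3 (5Z)-oct-5-en-2-yn-1-ol; 6 methyl 10,10-dimethoxydecanoate (1.5 equiv)
Product: 10 methyl 8-{5-methyl-4-[(2Z)-pent-2-en-1-yl]furan-3-yl}octanoate, via mixed acetal 7 (not isolated), via propargyl vinyl ether 8 (not isolated), via allenyl aldehyde 9 (not isolated)
Conditions: t-BuCO2H (5 mol%), o-xylene, 140 °C, MeOH distilled off; then 20 °C, CH2Cl2, Ph3PAuCl (2 mol%), AgSbF6 (2 mol%)
Reagents that add atoms: none
Why: acid-catalysed acetal exchange and loss of methanol give the propargyl vinyl ether, whose [3,3] propargyl Claisen (Saucy–Marbet) rearrangement forges C9–C13 and gives the β-allenyl aldehyde; cationic monovalent gold then triggers attack of the carbonyl oxygen on the central allene carbon and aromatisation to the 2-methylfuran (Kirsch-type Claisen/heterocyclisation), the racemic C9 centre of 9 being erased.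

Step 4
Reactants: 10 methyl 8-{5-methyl-4-[(2Z)-pent-2-en-1-yl]furan-3-yl}octanoate
Product: 12 methyl (9Z,12Z)-10-acetyl-9-formylpentadeca-9,12-dienoate, via furan endoperoxide 11 (not isolated)
Conditions: O2, hν (visible), 5,10,15,20-tetraphenylporphyrin (0.2 mol%), CH2Cl2, −78 °C; then Me2S (3 equiv), −78 → 0 °C
Reagents that add atoms: dioxygen, O=O
Why: [4+2] cycloaddition of singlet oxygen to the electron-rich furan and sulfide reduction of the endoperoxide give the Z-4-oxo-2-enal, the C9=C13 geometry being fixed by the furan ring and the side-chain Z alkene surviving because its ene reaction with singlet oxygen is orders of magnitude slower.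

Step 5
Reactants: 12 methyl (9Z,12Z)-10-acetyl-9-formylpentadeca-9,12-dienoate
Product: 14 methyl 8-[(5S)-5-hydroxy-3-oxo-2-[(2Z)-pent-2-en-1-yl]cyclopent-1-en-1-yl]octanoate, via hydroxydiene tautomer 13 (not isolated)
Conditions: 3,3′-bis(2,4,6-triisopropylphenyl)-1,1′-binaphthyl-2,2′-diyl hydrogen phosphate (10 mol%, the antipode that gives 14), toluene, 4 Å MS, 40 °C
Reagents that add atoms: none
Why: Proposed new method: the phosphoric acid enolises the methyl ketone to 13 and protonates the aldehyde to give a 1,4-dihydroxypentadienyl cation (the protonated, ring-opened tautomer of a hydroxy vinyl allene oxide) held as a contact ion pair by two O–H···O=P hydrogen bonds, and thermal conrotatory 4π closure (Piancatelli/Nazarov-type, formally a 5-enolendo aldol) forms C10–C11 with the phosphate-controlled sense of conrotation setting C10 as 5S; the closest known reactions are chiral phosphoric acid-catalysed aza-Piancatelli rearrangements, Brønsted-acid asymmetric Nazarov cyclisations and phosphoric acid-catalysed intramolecular aldolisations, while the non-asymmetric closure of Z-4-oxo-2-enals to 4-hydroxycyclopentenones is classical, and the step is an isomerisation.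

Step 6
Reactants: 14 methyl 8-[(5S)-5-hydroxy-3-oxo-2-[(2Z)-pent-2-en-1-yl]cyclopent-1-en-1-yl]octanoate
Product: 17 methyl 8-[(4S,5R)-4-bromo-5-hydroxy-3-oxo-2-[(2Z)-pent-2-en-1-yl]cyclopent-1-en-1-yl]octanoate, via bis-silyl dienol ether 15 (not isolated), via bromo silyl ether 16 (not isolated)
Conditions: LiN(iPr)2 (2.1 equiv), THF, −78 °C; Me3SiCl (2.5 equiv), −78 → −40 °C; N-bromosuccinimide (1.05 equiv), −78 °C; then citric acid, MeOH/H2O, 0 °C
Reagents that add atoms: N-bromosuccinimide, O=C1CCC(=O)N1Br; chlorotrimethylsilane, C[Si](C)(C)Cl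
Why: kinetic α′-deprotonation of the alkoxide gives the cross-conjugated dianion (no good leaving group next to the enolate), double silylation gives the 2-silyloxydiene, and electrophilic bromination of this silyl enol ether occurs at C11 anti to the C10 silyloxy group to set the trans 4S bromide (also the thermodynamic epimer), mild acid then freeing the alcohol; C10 is untouched and its descriptor changes from S to R only because CHBr outranks the alkene carbon.

## Compound list

1 | prop-2-yn-1-ol | C#CCO | starting material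
2 | (2Z)-1-bromopent-2-ene | CC/C=C\CBr | starting material
3 | (5Z)-oct-5-en-2-yn-1-ol | CC/C=C\CC#CCO | intermediate
4 | methyl undec-10-enoate | C=CCCCCCCCCC(=O)OC | starting material
5 | methyl 10-oxodecanoate | O=CCCCCCCCCC(=O)OC | intermediate (not isolated)
6 | methyl 10,10-dimethoxydecanoate | COC(OC)CCCCCCCCC(=O)OC | intermediate
7 | methyl 10-methoxy-10-{[(5Z)-oct-5-en-2-yn-1-yl]oxy}decanoate (mixed acetal, racemic) | COC(CCCCCCCCC(=O)OC)OCC#CC/C=C\CC | intermediate (not isolated)
8 | methyl 10-{[(5Z)-oct-5-en-2-yn-1-yl]oxy}dec-9-enoate (propargyl vinyl ether, E/Z mixture at C9=C10) | COC(=O)CCCCCCCC=COCC#CC/C=C\CC | intermediate (not isolated)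
9 | methyl 9-formyl-10-[(2Z)-pent-2-en-1-yl]dodeca-10,11-dienoate (allenyl aldehyde, racemic) | COC(=O)CCCCCCCC(C=O)C(C/C=C\CC)=C=C | intermediate (not isolated)
10 | methyl 8-{5-methyl-4-[(2Z)-pent-2-en-1-yl]furan-3-yl}octanoate | COC(=O)CCCCCCCc1coc(C)c1C/C=C\CC | intermediate
11 | methyl 8-{1-methyl-6-[(2Z)-pent-2-en-1-yl]-2,3,7-trioxabicyclo[2.2.1]hept-5-en-5-yl}octanoate (furan endoperoxide, racemic) | COC(=O)CCCCCCCC1=C(C/C=C\CC)C2(C)OOC1O2 | intermediate (not isolated)
12 | methyl (9Z,12Z)-10-acetyl-9-formylpentadeca-9,12-dienoate | COC(=O)CCCCCCC/C(C=O)=C(\C/C=C\CC)C(C)=O | intermediate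
13 | methyl (9Z,12Z)-9-formyl-10-(1-hydroxyethenyl)pentadeca-9,12-dienoate (hydroxydiene tautomer of 12) | COC(=O)CCCCCCC/C(C=O)=C(\C/C=C\CC)C(O)=C | intermediate (not isolated)
14 | methyl 8-[(5S)-5-hydroxy-3-oxo-2-[(2Z)-pent-2-en-1-yl]cyclopent-1-en-1-yl]octanoate | CC/C=C\CC1=C(CCCCCCCC(=O)OC)[C@@H](O)CC1=O | intermediate
15 | methyl 8-[(5S)-2-[(2Z)-pent-2-en-1-yl]-3,5-bis(trimethylsilyloxy)cyclopenta-1,3-dien-1-yl]octanoate | CC/C=C\CC1=C(CCCCCCCC(=O)OC)[C@@H](O[Si](C)(C)C)C=C1O[Si](C)(C)C | intermediate (not isolated)
16 | methyl 8-[(4S,5R)-4-bromo-3-oxo-2-[(2Z)-pent-2-en-1-yl]-5-(trimethylsilyloxy)cyclopent-1-en-1-yl]octanoate | CC/C=C\CC1=C(CCCCCCCC(=O)OC)[C@@H](O[Si](C)(C)C)[C@H](Br)C1=O | intermediate (not isolated)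
17 | methyl 8-[(4S,5R)-4-bromo-5-hydroxy-3-oxo-2-[(2Z)-pent-2-en-1-yl]cyclopent-1-en-1-yl]octanoate | CC/C=C\CC1=C(CCCCCCCC(=O)OC)[C@@H](O)[C@H](Br)C1=O | target

## Step count and risks

Total step count: 6. Longest linear sequence: 5 (steps 1, 3, 4, 5, 6; the branch through step 2 is equally long).

Steps most likely to fail, most risky first:

**Step 5 (asymmetric 4π closure).** The enantioselectivity is unproven, and the acid may isomerise the Z-enedione or move the skipped alkene into conjugation. The fallback sets out from keto-enal 12 and comes back at hydroxy enone 14. Compound 12 is closed without chiral control by the classical base-mediated route (Et3N, MeCN, 20 °C) to racemic methyl 8-{5-hydroxy-3-oxo-2-[(2Z)-pent-2-en-1-yl]cyclopent-1-en-1-yl}octanoate F1. F1 is then resolved by lipase-catalysed acylation (Burkholderia cepacia lipase, vinyl acetate, tert-butyl methyl ether, 30 °C, stopped near 52% conversion). By analogy with the rethrolones (allethrolone, jasmololone), the enzyme should acylate the R alcohol to methyl 8-[(5R)-5-acetoxy-3-oxo-2-[(2Z)-pent-2-en-1-yl]cyclopent-1-en-1-yl]octanoate F2 and leave the S alcohol 14, which is separated by chromatography. The approach changes from catalyst-controlled ring closure to racemic ring closure plus kinetic resolution, at the cost of a 50% ceiling on yield.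

**Step 3 (acetal exchange, Claisen, heterocyclisation in one flask).** The enolisable allenyl aldehyde 9 may isomerise to the conjugated dienal or self-condense in the hot acidic stage. The fallback sets out from alcohol 3 and acetal 6 and comes back at furan 10. Acetal 6 and 3 (2.2 equiv) are transacetalised (pyridinium p-toluenesulfonate, benzene, 5 Å MS, 60 °C) to methyl 10,10-bis{[(5Z)-oct-5-en-2-yn-1-yl]oxy}decanoate F3. Gassman-type elimination (Me3SiOSO2CF3, iPr2NEt, CH2Cl2, −20 °C) then gives propargyl vinyl ether 8, now isolated, with one equivalent of 3 recovered. Compound 8 is carried to 10 at 20 °C by a monovalent gold-catalysed propargyl Claisen/heterocyclisation cascade (Ph3PAuCl/AgSbF6, 2 mol% each, CH2Cl2). The sigmatropic step is thus moved from a thermal acid-mediated cascade to a discrete vinyl ether and room-temperature metal catalysis, so 9 is never exposed to hot acid.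

**Step 6 (bromination next to a free or transiently silylated alcohol).** Risks are β-elimination to a cyclopentadienone, γ-enolisation, and epoxide closure of the bromohydrin on work-up. The fallback sets out from 14 and comes back at 17. Compound 14 is protected (tert-butyldimethylsilyl chloride, imidazole, DMF) as methyl 8-[(5S)-5-(tert-butyldimethylsilyloxy)-3-oxo-2-[(2Z)-pent-2-en-1-yl]cyclopent-1-en-1-yl]octanoate F4. Internal-quench enolisation (LiN(iPr)2 premixed with Me3SiCl, THF, −78 °C) gives methyl 8-[(5S)-5-(tert-butyldimethylsilyloxy)-2-[(2Z)-pent-2-en-1-yl]-3-(trimethylsilyloxy)cyclopenta-1,3-dien-1-yl]octanoate F5. N-Bromosuccinimide at −78 °C then gives methyl 8-[(4S,5R)-4-bromo-5-(tert-butyldimethylsilyloxy)-3-oxo-2-[(2Z)-pent-2-en-1-yl]cyclopent-1-en-1-yl]octanoate F6, and buffered HF·pyridine (THF, 0 °C) releases 17. This replaces the transient-silyl dianion protocol with a protecting-group sequence in which no alkoxide ever sits beside the new C–Br bond.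

Further compounds

F1 | step 5 | racemic methyl 8-{5-hydroxy-3-oxo-2-[(2Z)-pent-2-en-1-yl]cyclopent-1-en-1-yl}octanoate | CC/C=C\CC1=C(CCCCCCCC(=O)OC)C(O)CC1=O
F2 | step 5 | methyl 8-[(5R)-5-acetoxy-3-oxo-2-[(2Z)-pent-2-en-1-yl]cyclopent-1-en-1-yl]octanoate | CC/C=C\CC1=C(CCCCCCCC(=O)OC)[C@H](OC(C)=O)CC1=O
F3 | step 3 | methyl 10,10-bis{[(5Z)-oct-5-en-2-yn-1-yl]oxy}decanoate | COC(=O)CCCCCCCCC(OCC#CC/C=C\CC)OCC#CC/C=C\CC
F4 | step 6 | methyl 8-[(5S)-5-(tert-butyldimethylsilyloxy)-3-oxo-2-[(2Z)-pent-2-en-1-yl]cyclopent-1-en-1-yl]octanoate | CC/C=C\CC1=C(CCCCCCCC(=O)OC)[C@@H](O[Si](C)(C)C(C)(C)C)CC1=O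
F5 | step 6 | methyl 8-[(5S)-5-(tert-butyldimethylsilyloxy)-2-[(2Z)-pent-2-en-1-yl]-3-(trimethylsilyloxy)cyclopenta-1,3-dien-1-yl]octanoate | CC/C=C\CC1=C(CCCCCCCC(=O)OC)[C@@H](O[Si](C)(C)C(C)(C)C)C=C1O[Si](C)(C)C
F6 | step 6 | methyl 8-[(4S,5R)-4-bromo-5-(tert-butyldimethylsilyloxy)-3-oxo-2-[(2Z)-pent-2-en-1-yl]cyclopent-1-en-1-yl]octanoate | CC/C=C\CC1=C(CCCCCCCC(=O)OC)[C@@H](O[Si](C)(C)C(C)(C)C)[C@H](Br)C1=O
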